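A direct plan would start from genistein A1 and would cap its three phenols as methyl ethers to give the trimethyl ether A2.
One portion of A2 would be chlorinated at C8 to the 8-chloro compound A3 and freed again with BBr3 to 8-chlorogenistein A4, and another portion of A2 would be iodinated at C8 to the 8-iodo compound A5.
A4 and A5 would then be joined by a copper-catalysed Ullmann etherification to the diaryl ether A6, and A6 would be demethylated at the end to the target.
Its weakest points would be:
(a) the etherification, which would have to pick the 4'-OH among three free phenols and force it onto a di-ortho-oxygenated, electron-rich 8-iodochromone, a pairing without precedent, on material that already holds both halves;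
(b) the two C8 halogenations, whose site (C8 against C6 and the anisyl ring) would rest on innate preference alone;
(c) the closing threefold demethylation with a large excess of BBr3 on the finished skeleton, the last of three steps (of six) that only move methyl groups.

Plan of the new route
The retrosynthesis first cuts both C5–O bonds: on each ring A the C5–H is peri to the C4=O of its own pyranone, the only C–H a carbonyl-bound metal can reach through a five-membered metallacycle, and C8 is already filled (Cl, aryloxy).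
Without the C5 oxygens each ring A is a C2v-symmetric 2-substituted resorcinol, so cutting each pyranone (C4–C4a, C2–C3, O1–C2) back to an arylacetic acid and the carbon of DMF leaves one possible regiochemistry.
The last cut is the ether C–O bond on the phenylene ring: an unhindered aryl iodide plus 2,6-dimethoxyphenol.
Forward, the rings arise in the order diaryl ether, pyranone of the chloro half, pyranone of the aryloxy half; both C5–OH groups come last, in one operation, on a precursor built in four steps from symmetric blocks.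
No chromone is halogenated, no two isoflavones are coupled, no choice among free phenols is needed and nothing is methylated: chlorine and the ether oxygen are bought in place.
Key step: step 5

Remark: the target has no stereocentre, and its aryl–chromone and diaryl ether axes are assumed to rotate freely, so no configuration has to be set.

Step 1
Reactants: 1 2,6-dimethoxyphenol (1.5 equiv); 2 2-(4-iodophenyl)acetic acid
Product: 3 2-[4-(2,6-dimethoxyphenoxy)phenyl]acetic acid
Conditions: CuI (10 mol%), picolinic acid (20 mol%), K3PO4 (3.5 equiv), DMSO, 90 °C, Ar; then aq. HCl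
Reagents that add atoms: none
Why: Ullmann-type diaryl ether synthesis in its favourable polarity (hindered, electron-rich phenoxide on an unhindered aryl iodide, the pairing for which the CuI/picolinic acid system is established), with the carboxylate of 2 as a spectator; 1 is symmetric, so the ether oxygen is placed between two equivalent oxygens without any choice.

Step 2
Reactants: 3 2-[4-(2,6-dimethoxyphenoxy)phenyl]acetic acid; 4 2-chlorobenzene-1,3-diol (1.5 equiv)
Product: 6 8-chloro-3-[4-(2,6-dimethoxyphenoxy)phenyl]-7-hydroxy-4H-chromen-4-one, via deoxybenzoin 5 (not isolated)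
Conditions: BF3·OEt2 (solvent), 85 °C; then DMF, MsCl, 70 °C; aq. NaOAc
Reagents that add atoms: N,N-dimethylformamide, CN(C)C=O
Why: BF3-mediated Friedel–Crafts acylation can only occur at C4 (= C6) of symmetric 2-chlororesorcinol, and the one-pot Vilsmeier-type C-formylation of the benzylic CH2 closes through the only ortho hydroxyl (the one next to Cl) to the 8-chloro-7-hydroxyisoflavone (deoxybenzoin route to isoflavones); the methoxy-substituted ring of 3 should stay untouched under BF3·OEt2, as it does with other methoxyphenylacetic acids.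

Step 3
Reactants: 6 8-chloro-3-[4-(2,6-dimethoxyphenoxy)phenyl]-7-hydroxy-4H-chromen-4-one
Product: 7 8-chloro-3-[4-(2,6-dihydroxyphenoxy)phenyl]-7-hydroxy-4H-chromen-4-one
Conditions: BBr3 (6 equiv), CH2Cl2, −78 °C to rt; then H2O
Reagents that add atoms: none
Why: BBr3 cleavage of the two aryl methyl ethers, to which the diaryl ether, the aryl chloride and the chromone are inert; the 2-aryloxyresorcinol set free is again symmetric about the ether oxygen.

Step 4
Reactants: 7 8-chloro-3-[4-(2,6-dihydroxyphenoxy)phenyl]-7-hydroxy-4H-chromen-4-one; 8 2-(4-hydroxyphenyl)acetic acid (1.3 equiv)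
Product: 10 8-chloro-7-hydroxy-3-(4-{[7-hydroxy-3-(4-hydroxyphenyl)-4-oxo-4H-chromen-8-yl]oxy}phenyl)-4H-chromen-4-one, via deoxybenzoin 9 (not isolated)
Conditions: BF3·OEt2 (solvent), 85 °C; then DMF, MsCl, 70 °C; aq. NaOAc
Reagents that add atoms: N,N-dimethylformamide, CN(C)C=O
Why: The same Friedel–Crafts acylation and formylative annulation: the free resorcinol ring is the only strongly activated ring (the 7-hydroxychromone ring is a deactivated vinylogous acid), it can be acylated only at C4 (= C6), and closure through the hydroxyl between the acyl group and the ether oxygen places the aryloxy group at C8.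

Step 5
Reactants: 10 8-chloro-7-hydroxy-3-(4-{[7-hydroxy-3-(4-hydroxyphenyl)-4-oxo-4H-chromen-8-yl]oxy}phenyl)-4H-chromen-4-one
Product: 13 Bisoflavolin I, via tris(trifluoroacetate) 11 (not isolated), via pentakis(trifluoroacetate) 12 (not isolated)
Conditions: (CF3CO)2O/CF3CO2H (1:3), rt; then [RuCl2(p-cymene)]2 (10 mol%), PhI(OCOCF3)2 (4.5 equiv), 80 °C; then aq. NaHCO3/THF, rt
Reagents that add atoms: [bis(trifluoroacetoxy)iodo]benzene, O=C(OI(OC(=O)C(F)(F)F)c1ccccc1)C(F)(F)F
Why: In the anhydride medium the three phenols of 10 are first masked as electron-poor trifluoroacetates (11), which shields the phenolic rings from the hypervalent iodine oxidant; the divalent ruthenium trifluoroacetate formed from [RuCl2(p-cymene)]2 binds each pyranone C4=O and cleaves the peri C5–H by carboxylate-assisted metalation to a five-membered ruthenacycle, PhI(OCOCF3)2 oxidises this to a tetravalent ruthenium trifluoroacetate, and C–O reductive elimination leaves a C5–OCOCF3 ester (12), all five esters being hydrolysed on work-up. The closest known reaction type is the carbonyl-directed ruthenium- or palladium-catalysed ortho C–H oxygenation of aryl ketones in CF3CO2H/(CF3CO)2O, which has been carried out at C5 of chromones and flavones. No ring is closed and no stereocentre is formed. The selectivity needed is C5 over C6 on each ring A and over C2'/C6' of the 3-aryl rings: C5–H is the only C–H that C4=O can reach through a five-membered metallacycle, C6–H cannot chelate at all, the aryl ortho C–H would need a six-membered metallacycle across a twisted aryl–chromone bond, and C8 is already filled by Cl or by the aryloxy group. Over-oxidation should be held back because each new oxygen is formed as a deactivating trifluoroacetate and not as a free phenol.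

Compound list
1 | 2,6-dimethoxyphenol | COc1cccc(OC)c1O | starting material
2 | 2-(4-iodophenyl)acetic acid | OC(=O)Cc1ccc(I)cc1 | starting material
3 | 2-[4-(2,6-dimethoxyphenoxy)phenyl]acetic acid | COc1cccc(OC)c1Oc1ccc(CC(=O)O)cc1 | intermediate
4 | 2-chlorobenzene-1,3-diol (2-chlororesorcinol) | Oc1cccc(O)c1Cl | starting material
5 | 1-(3-chloro-2,4-dihydroxyphenyl)-2-[4-(2,6-dimethoxyphenoxy)phenyl]ethan-1-one | COc1cccc(OC)c1Oc1ccc(CC(=O)c2ccc(O)c(Cl)c2O)cc1 | intermediate
6 | 8-chloro-3-[4-(2,6-dimethoxyphenoxy)phenyl]-7-hydroxy-4H-chromen-4-one | O=c1c(-c2ccc(Oc3c(OC)cccc3OC)cc2)coc2c(Cl)c(O)ccc12 | intermediate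
7 | 8-chloro-3-[4-(2,6-dihydroxyphenoxy)phenyl]-7-hydroxy-4H-chromen-4-one | O=c1c(-c2ccc(Oc3c(O)cccc3O)cc2)coc2c(Cl)c(O)ccc12 | intermediate
8 | 2-(4-hydroxyphenyl)acetic acid | OC(=O)Cc1ccc(O)cc1 | starting material
9 | 8-chloro-3-[4-({2,6-dihydroxy-3-[2-(4-hydroxyphenyl)acetyl]phenyl}oxy)phenyl]-7-hydroxy-4H-chromen-4-one | O=c1c(-c2ccc(Oc3c(O)ccc(C(=O)Cc4ccc(O)cc4)c3O)cc2)coc2c(Cl)c(O)ccc12 | intermediate
10 | 8-chloro-7-hydroxy-3-(4-{[7-hydroxy-3-(4-hydroxyphenyl)-4-oxo-4H-chromen-8-yl]oxy}phenyl)-4H-chromen-4-one | O=c1c(-c2ccc(Oc3c(O)ccc4c(=O)c(-c5ccc(O)cc5)coc34)cc2)coc2c(Cl)c(O)ccc12 | intermediate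
11 | tris(trifluoroacetate) of 10 (both 7-O and the 4'-O esterified) | O=c1c(-c2ccc(Oc3c(OC(=O)C(F)(F)F)ccc4c(=O)c(-c5ccc(OC(=O)C(F)(F)F)cc5)coc34)cc2)coc2c(Cl)c(OC(=O)C(F)(F)F)ccc12 | intermediate
12 | pentakis(trifluoroacetate) of 13 (both 5-O, both 7-O and the 4'-O esterified) | O=c1c(-c2ccc(Oc3c(OC(=O)C(F)(F)F)cc(OC(=O)C(F)(F)F)c4c(=O)c(-c5ccc(OC(=O)C(F)(F)F)cc5)coc34)cc2)coc2c(Cl)c(OC(=O)C(F)(F)F)cc(OC(=O)C(F)(F)F)c12 | intermediate
13 | Bisoflavolin I, 8-chloro-3-(4-{[5,7-dihydroxy-3-(4-hydroxyphenyl)-4-oxo-4H-chromen-8-yl]oxy}phenyl)-5,7-dihydroxy-4H-chromen-4-one (achiral) | O=c1c(-c2ccc(Oc3c(O)cc(O)c4c(=O)c(-c5ccc(O)cc5)coc34)cc2)coc2c(Cl)c(O)cc(O)c12 | target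

Total step count: 5. Longest linear sequence: 5 steps (1 and 2 to 13).

Steps most likely to fail

Step 5 (twofold peri C–H hydroxylation). What may go wrong: the oxidant attacks the phenoxy-substituted phenylene ring by electron transfer before the deactivated rings A are metalated, or the reaction stalls after the first hydroxylation. The fallback sets out from 2 and comes back at 13; it carries the C5 oxygens in from the start and uses no C–H oxidation. 2 would be coupled under the conditions of step 1 with commercial 2,4,6-trimethoxyphenol (COc1cc(OC)c(O)c(OC)c1) to 2-[4-(2,4,6-trimethoxyphenoxy)phenyl]acetic acid F1. BBr3 in CH2Cl2, followed by a methanol quench at reflux, would give methyl 2-[4-(2,4,6-trihydroxyphenoxy)phenyl]acetate F2. Acylation with 8 and annulation as in step 4 would give methyl 2-[4-({5,7-dihydroxy-3-(4-hydroxyphenyl)-4-oxo-4H-chromen-8-yl}oxy)phenyl]acetate F3. Aqueous HCl in dioxane at reflux would give 2-[4-({5,7-dihydroxy-3-(4-hydroxyphenyl)-4-oxo-4H-chromen-8-yl}oxy)phenyl]acetic acid F4. F4 would then acylate 2-chlorobenzene-1,3,5-triol F5 (from phloroglucinol and N-chlorosuccinimide) in BF3·OEt2, and the DMF/MsCl annulation would give 13. The price is that each ring closure could then use either ortho hydroxyl, so each annulation would need separation of the 8-substituted from the 6-substituted ring-closure isomer.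

Step 4 (second acylation and annulation). What may go wrong: the polyphenolic chromone 7 dissolves poorly in the Lewis acid and is esterified at oxygen instead of acylated at carbon, so that the Friedel–Crafts stage stalls. The fallback sets out from 3 and comes back at 10; it inverts the order of the two annulations, so that each Friedel–Crafts acylation is run on a small, soluble resorcinol. 3 with BBr3 in CH2Cl2, then methanol at reflux, would give methyl 2-[4-(2,6-dihydroxyphenoxy)phenyl]acetate F6. Acylation with 8 in BF3·OEt2 and DMF/MsCl annulation would give methyl 2-[4-({7-hydroxy-3-(4-hydroxyphenyl)-4-oxo-4H-chromen-8-yl}oxy)phenyl]acetate F7. Aqueous HCl in dioxane at reflux would give 2-[4-({7-hydroxy-3-(4-hydroxyphenyl)-4-oxo-4H-chromen-8-yl}oxy)phenyl]acetic acid F8. F8 with an excess of 4 under the conditions of step 2 would give 10.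

Step 1 (copper-catalysed etherification). What may go wrong: slow turnover because the di-ortho-substituted phenoxide and the carboxylate both tie up copper, with reductive loss of iodine from 2. The fallback sets out from 1 and comes back at 3; it is metal-free. Nucleophilic aromatic substitution of 1 on 1-(4-fluorophenyl)ethan-1-one (CC(=O)c1ccc(F)cc1; K2CO3, DMF, 140 °C) would give 1-[4-(2,6-dimethoxyphenoxy)phenyl]ethan-1-one F9. A Willgerodt–Kindler reaction (S8, morpholine, 130 °C) would give 2-[4-(2,6-dimethoxyphenoxy)phenyl]-1-(morpholin-4-yl)ethane-1-thione F10. Hydrolysis with NaOH in aqueous ethanol at reflux, then acid, would give 3.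

Further compounds
F1 | step 5 | 2-[4-(2,4,6-trimethoxyphenoxy)phenyl]acetic acid | COc1cc(OC)c(Oc2ccc(CC(=O)O)cc2)c(OC)c1
F2 | step 5 | methyl 2-[4-(2,4,6-trihydroxyphenoxy)phenyl]acetate | COC(=O)Cc1ccc(Oc2c(O)cc(O)cc2O)cc1
F3 | step 5 | methyl 2-[4-({5,7-dihydroxy-3-(4-hydroxyphenyl)-4-oxo-4H-chromen-8-yl}oxy)phenyl]acetate | COC(=O)Cc1ccc(Oc2c(O)cc(O)c3c(=O)c(-c4ccc(O)cc4)coc23)cc1
F4 | step 5 | 2-[4-({5,7-dihydroxy-3-(4-hydroxyphenyl)-4-oxo-4H-chromen-8-yl}oxy)phenyl]acetic acid | OC(=O)Cc1ccc(Oc2c(O)cc(O)c3c(=O)c(-c4ccc(O)cc4)coc23)cc1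
F5 | step 5 | 2-chlorobenzene-1,3,5-triol | Oc1cc(O)c(Cl)c(O)c1
F6 | step 4 | methyl 2-[4-(2,6-dihydroxyphenoxy)phenyl]acetate | COC(=O)Cc1ccc(Oc2c(O)cccc2O)cc1
F7 | step 4 | methyl 2-[4-({7-hydroxy-3-(4-hydroxyphenyl)-4-oxo-4H-chromen-8-yl}oxy)phenyl]acetate | COC(=O)Cc1ccc(Oc2c(O)ccc3c(=O)c(-c4ccc(O)cc4)coc23)cc1
F8 | step 4 | 2-[4-({7-hydroxy-3-(4-hydroxyphenyl)-4-oxo-4H-chromen-8-yl}oxy)phenyl]acetic acid | OC(=O)Cc1ccc(Oc2c(O)ccc3c(=O)c(-c4ccc(O)cc4)coc23)cc1
F9 | step 1 | 1-[4-(2,6-dimethoxyphenoxy)phenyl]ethan-1-one | COc1cccc(OC)c1Oc1ccc(C(C)=O)cc1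
F10 | step 1 | 2-[4-(2,6-dimethoxyphenoxy)phenyl]-1-(morpholin-4-yl)ethane-1-thione | COc1cccc(OC)c1Oc1ccc(CC(=S)N2CCOCC2)cc1
A1 | direct plan | genistein, 5,7-dihydroxy-3-(4-hydroxyphenyl)-4H-chromen-4-one | O=c1c(-c2ccc(O)cc2)coc2cc(O)cc(O)c12
A2 | direct plan | 5,7-dimethoxy-3-(4-methoxyphenyl)-4H-chromen-4-one | COc1ccc(-c2coc3cc(OC)cc(OC)c3c2=O)cc1
A3 | direct plan | 8-chloro-5,7-dimethoxy-3-(4-methoxyphenyl)-4H-chromen-4-one | COc1ccc(-c2coc3c(Cl)c(OC)cc(OC)c3c2=O)cc1
A4 | direct plan | 8-chloro-5,7-dihydroxy-3-(4-hydroxyphenyl)-4H-chromen-4-one (8-chlorogenistein) | O=c1c(-c2ccc(O)cc2)coc2c(Cl)c(O)cc(O)c12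
A5 | direct plan | 8-iodo-5,7-dimethoxy-3-(4-methoxyphenyl)-4H-chromen-4-one | COc1ccc(-c2coc3c(I)c(OC)cc(OC)c3c2=O)cc1
A6 | direct plan | 8-chloro-3-[4-({5,7-dimethoxy-3-(4-methoxyphenyl)-4-oxo-4H-chromen-8-yl}oxy)phenyl]-5,7-dihydroxy-4H-chromen-4-one | O=c1c(-c2ccc(Oc3c(OC)cc(OC)c4c(=O)c(-c5ccc(OC)cc5)coc34)cc2)coc2c(Cl)c(O)cc(O)c12
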